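Reading stops at 8.00 h, and you want what the same flask holds at 40 h.

| flask | substrate | partner | initiator | remark | time |
|---|---|---|---|---|---|
| blue | 0.25 M (in portions, 4) | 0.263 M | 6.2 mM | the very flask that is asked about, followed so far; portions every 30 min |  |
| flask | 0.25 M (in portions, 4) | 0.263 M | 6.2 mM | the portions of substrate follow each other after 30 min, the first at the start | 40 h |

blue run (percent of the substrate charged)

| time / h | over-reaction product / % | target / % | first chain carrier / % | substrate / % |
|---|---|---|---|---|
| 0.417 | 0 | 2 | 0 | 23 |
| 1.33 | 3 | 9 | 2 | 67 |
| 2.50 | 4 | 15 | 0 | 83 |
| 3.00 | 7 | 12 | 6 | 80 |
| 5.00 | 11 | 16 | 0 | 70 |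
| 6.00 | 14 | 20 | 0 | 66 |
| 8.00 | 20 | 19 | 0 | 57 |

(scatter of a reading: 2 percentage points)

1. the species in which most of what was charged as substrate, at 40 h sits (over-reaction product / first chain carrier / target / substrate)
2. the largest share itself, whichever of these holds it, in percent of the substrate charged

- percentages count the whole charge, also what has not yet gone in

1. Compare rates on the last stretch. From 5.00 h to 8.00 h the over-reaction product gains 9 percentage points, and carried straight on that gives 116 % at 40 h.

2. That fails at once, being more than the whole charge of substrate. So the pace must drift down, but what slows it? My candidate is the partner, charged at just 105 % of the substrate charge. I assume one partner goes into each target and a second into each over-reaction product, which makes it the likely limiting reagent. The readings show no partner, so this stays an assumption.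

3. Next, the target. It gains 3 points on that stretch, less than the over-reaction product, and its last readings are 20 % and 19 %, within the scatter of 2 points. So hold [target] at 19 %. Then half of what the partner charge leaves after that target is 43.1 %, the partner ceiling on the over-reaction product while [target] stays there.

4. Is there time to reach it? By my count 46.2 % of partner, on the substrate scale, is unspent at 8.00 h. At the last pace that lasts 7.70 h, less than the 32.0 h remaining. The pace will fall with [partner], yet the time remaining is 4.16 times that span, so I commit to the ceiling, with substrate near 33.9 %.

5. The forecast names over-reaction product at 50 %: “probably around 50%, with wide uncertainty”. My reckoning names the same species at a lower share, 43.1 %.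

    initiator → 2 initiating radical (k = 5.80 × 10⁻⁴ min⁻¹)
    2 first chain carrier → ended chains (k = 1.00 × 10⁹ M⁻¹ s⁻¹)
    partner + target → over-reaction product (k = 0.0200 M⁻¹ min⁻¹)
    substrate + second chain carrier → by-product + first chain carrier (k = 3.70 × 10⁵ M⁻¹ min⁻¹)
    partner + first chain carrier ⇌ target + second chain carrier (K = 7.00, k = 1.60 × 10⁵ M⁻¹ min⁻¹)
    substrate + initiating radical → capped initiator + first chain carrier (k = 1.90 × 10⁵ M⁻¹ s⁻¹)

The flask gives over-reaction product as the largest share at 40 h, 42.8 %, against the ceiling of 43.1 %. At that time 1.5 % of the partner charged is still there, and partner is the first charge to run out. Now take the neighbour flask charged with 0.11 M of partner, all else as in this flask, whose target stands at 14.9 % at the end. Half of what its partner charge leaves after that target puts its ceiling at 14.6 %. That neighbour flask ends with 14.0 % of over-reaction product.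

The numbers in the tables come from a simulation on assumed constants, and the scatter is random.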